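Alder gets its X slowly, ash its G slowly, and larch everything at once, from the same charges.

| setting | alder | ash | larch |
|---|---|---|---|
| X | 0.050 M (fed, over 25 h) | 0.050 M | 0.050 M |
| G | 0.0475 M | 0.0475 M (fed, over 25 h) | 0.0475 M |
| L | 0.0100 M | 0.0100 M | 0.0100 M |
| Q | 2.5 mM | 2.5 mM | 2.5 mM |
| time | 40 h | 40 h | 40 h |
| remark | all else is in the flask from the start; the feed brings no volume worth counting | all else is in the flask from the start; the feed brings no volume worth counting | everything together at the start |

    X + G + Q → Q + D (k1 = 1200 M⁻² h⁻¹)
    X + L → X.L (k2 = 1.5 M⁻¹ h⁻¹)
    G + Q → G.Q (k3 = 1.2 M⁻¹ h⁻¹)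

- the flask that comes out highest in amount of D, in percent of the X charged, or "all alike" when all lie within 1.5 percentage points (alder / ash / larch / all alike)
- D at the end, in percent of the X charged, alder
- D at the end, in percent of the X charged, ash
- D at the end, in percent of the X charged, larch

I count turnovers. To use up the X charged, each Q must turn over 20.0 times on average. Q can make D with X and G, or it can join G as G.Q, an off-cycle form that no step in the scheme leaves. G and Q stand in both rates, so they cancel:

turnovers per Q lost = 1200 M⁻² h⁻¹ × [X] / 1.2 M⁻¹ h⁻¹ = 50.0 at the full charge of X

Now I use fractions: x of the X charge left, d of it made into D, z of the Q lost. Dividing by the turnovers needed gives: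

change in d per change in z = Y·x, with Y = 2.50

Y is the catalyst yield, the fraction of the X charge made into D per whole catalyst charge lost at x = 1. It is a turnover number written in charges.

For larch, I first ignore L, so x = 1 − d and d = 1 − exp(−Y·z). G falls as D forms, so I take its mean as a third of its charge:

z = 0.532, so d = 73.6 %

L can take 20.0 % of the X charge at most, so my low estimate for larch is 58.9 %.

In alder, X at full G and Q has a half-life of 4.86 h, shorter than the 25 h feed, so early in the feed x tends toward feed rate over consumption. That half-life lengthens as G and Q fall, and x then climbs. I still take the early level as a rough x while Q is lost, and I hold G at its charge for z: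

x = 0.281, z = 0.759, so d = 53.3 %

That rough figure is below my low estimate for larch. Ash I do not reckon.

The forecast says larch, with alder 50 % (44 % to 56 %), ash 63 % (57 % to 68 %) and larch 69 % (64 % to 74 %). Its ground is that “the three-body product step runs fastest while both X and G are concentrated”.

The simulation gives larch, with alder 49.9 %, ash 61.9 % and larch 70.4 %.

In larch, step one had done half of its turnover up to the end by 4.47 h, and the capture of Q by 9.39 h. In alder, G.Q already held 67.7 % of the catalyst at 25.0 h, with D at 37.4 %. Dividing final d by Y times final G.Q gives the mean x at which Q was lost: 0.481 in larch and 0.254 in alder.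

Take the neighbour of larch with 0.0010 M of Q. There Y = 1.00, lower than the 2.50 of larch, so without L I expect 41.3 % at my z, or 59.3 % with G held at charge. The flask gives 47.9 %, with G.Q at 75.4 %.

The rate constants belong to no real substance, and the outcome is calculated.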